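Assumption: in step 5 the quinine-derived thiourea is taken to give the (S)-adduct 9, as in published chalcone/malonate additions; if the sense is reversed, the quinidine-derived pseudoenantiomer is used with no other change.

**Retrosynthetic overview**
1. Kuwanon W ⇐ hepta-O-allyl ether; the ring methyl comes from an enol triflate (cuprate coupling), itself from a regiodefined silyl enol ether.
2. Cyclohexene ring (formed last) ⇐ intramolecular Mukaiyama–Michael closure (C1–C6) of an aryl-ketone silyl enol ether onto a flavon-8-yl enone.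
3. That enone ⇐ intermolecular aldol condensation joining a "western" methyl ketone to the "eastern" flavone-8-carbaldehyde (the convergent C–C bond).
4. Western stereocentre ⇐ catalytic asymmetric intermolecular Michael addition of dimethyl malonate to a chalcone made by Claisen–Schmidt aldol; the chromene ring is formed first.
5. Flavone (pyranone ring formed second) ⇐ intermolecular Claisen condensation, C-prenylation, cyclodehydration, then C8 formylation.

Abbreviations in names: allyl = prop-2-en-1-yl; TBS = tert-butyldimethylsilyl; ArB = 2,4-bis(allyloxy)phenyl; Chr = 5-(allyloxy)-2,2-dimethyl-2H-chromen-6-yl; Fl = 5,7-bis(allyloxy)-2-[2,4-bis(allyloxy)phenyl]-3-(3-methylbut-2-en-1-yl)-4-oxo-4H-chromen-8-yl.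

**Western half**

Step 1
Reactants: 1 2,4-dihydroxyacetophenone; 2 3-methylbut-2-enal
Product: 3 1-(5-hydroxy-2,2-dimethyl-2H-chromen-6-yl)ethan-1-one
Conditions: pyridine, 120 °C
Reagents that add atoms: none
Why: Aldol-type (Knoevenagel) condensation at C3 of the resorcinol followed by oxa-6π electrocyclisation builds the chromene, and the 4-OH closes the ring because the 2-OH is chelated to the ketone.

Step 2
Reactants: 3 1-(5-hydroxy-2,2-dimethyl-2H-chromen-6-yl)ethan-1-one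
Product: 4 1-[5-(allyloxy)-2,2-dimethyl-2H-chromen-6-yl]ethan-1-one
Conditions: allyl bromide, K2CO3, DMF, 60 °C
Reagents that add atoms: allyl bromide, C=CCBr
Why: Williamson etherification of the chelated phenol gives an ether that survives base, organometallics and silyl Lewis acids and is removable at the end without acid.

Step 3
Reactants: 5 2,4-dihydroxybenzaldehyde
Product: 6 2,4-bis(allyloxy)benzaldehyde
Conditions: allyl bromide, K2CO3, DMF, 60 °C
Reagents that add atoms: allyl bromide, C=CCBr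
Why: Double Williamson etherification.

Step 4
Reactants: 4 1-[5-(allyloxy)-2,2-dimethyl-2H-chromen-6-yl]ethan-1-one; 6 2,4-bis(allyloxy)benzaldehyde
Product: 7 (E)-1-Chr-3-ArB-prop-2-en-1-one (chalcone)
Conditions: KOH, EtOH/H2O, rt
Reagents that add atoms: none
Why: Claisen–Schmidt aldol condensation of a methyl ketone with a non-enolisable aldehyde, with E1cB dehydration giving the E-enone.

Step 5
Reactants: 7 (E)-1-Chr-3-ArB-prop-2-en-1-one; 8 dimethyl malonate
Product: 9 dimethyl 2-[(1S)-1-ArB-3-Chr-3-oxopropyl]propanedioate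
Conditions: 1-[3,5-bis(trifluoromethyl)phenyl]-3-[(8S,9S)-6′-methoxycinchonan-9-yl]thiourea (10 mol %), toluene, rt, 3–5 d
Reagents that add atoms: none
Why: Bifunctional thiourea/amine-catalysed asymmetric intermolecular Michael addition, in which the catalyst hydrogen-bonds the enone and delivers the malonate to one face of the β-carbon, sets the benzylic stereocentre (S) that controls all later ones.

Step 6
Reactants: 9 dimethyl 2-[(1S)-1-ArB-3-Chr-3-oxopropyl]propanedioate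
Product: 10 methyl (3S)-3-ArB-5-Chr-5-oxopentanoate
Conditions: LiCl, H2O, DMSO, 130 °C
Reagents that add atoms: none
Why: Krapcho dealkoxycarbonylation removes one ester without touching the stereocentre (not α to a carbonyl), at a temperature below aryl allyl ether Claisen rearrangement.

Step 7
Reactants: 10 methyl (3S)-3-ArB-5-Chr-5-oxopentanoate
Product: 11 methyl (3R,4Z)-3-ArB-5-Chr-5-(TBS-oxy)pent-4-enoate
Conditions: tBuMe2SiOTf, Et3N, CH2Cl2, −78 → 0 °C
Reagents that add atoms: tert-butyldimethylsilyl trifluoromethanesulfonate, CC(C)(C)[Si](C)(C)OS(=O)(=O)C(F)(F)F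
Why: Soft enolisation of the only ketone gives the Z silyl enol ether, which masks the aryl ketone and stores a regiodefined nucleophile at the future C6 (the descriptor changes only by CIP priority).

Step 8
Reactants: 11 methyl (3R,4Z)-3-ArB-5-Chr-5-(TBS-oxy)pent-4-enoate
Product: 12 (3R,4Z)-3-ArB-5-Chr-5-(TBS-oxy)-N-methoxy-N-methylpent-4-enamide
Conditions: MeNH(OMe)·HCl, iPrMgCl, THF, −20 °C
Reagents that add atoms: N,O-dimethylhydroxylamine hydrochloride, CNOC.Cl
Why: Aminolysis of the methyl ester by the chloromagnesium amide gives the Weinreb amide.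

Step 9
Reactants: 12 (3R,4Z)-3-ArB-5-Chr-5-(TBS-oxy)-N-methoxy-N-methylpent-4-enamide
Product: 13 (4R,5Z)-4-ArB-6-Chr-6-(TBS-oxy)hex-5-en-2-one
Conditions: MeMgBr, THF, 0 °C
Reagents that add atoms: methylmagnesium bromide, C[Mg]Br
Why: Grignard addition to the Weinreb amide stops at the chelated tetrahedral intermediate and gives the methyl ketone on work-up.

**Eastern half (flavone)**

Step 10
Reactants: 14 2,4,6-trihydroxyacetophenone
Product: 15 1-[2-hydroxy-4,6-bis(allyloxy)phenyl]ethan-1-one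
Conditions: allyl bromide (2.05 equiv), K2CO3, acetone, reflux
Reagents that add atoms: allyl bromide, C=CCBr
Why: Williamson etherification stops at the bis-ether because the remaining ortho-OH is chelated to the carbonyl.

Step 11
Reactants: 15 1-[2-hydroxy-4,6-bis(allyloxy)phenyl]ethan-1-one
Product: 16 1-[2-hydroxy-3-iodo-4,6-bis(allyloxy)phenyl]ethan-1-one
Conditions: N-iodosuccinimide, MeCN, 0 °C → rt
Reagents that add atoms: N-iodosuccinimide, O=C1CCC(=O)N1I
Why: Electrophilic aromatic iodination goes ortho to the free phenol (C3), as known for the 4,6-dimethyl ether, placing iodine on the carbon that becomes C8 of the flavone.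

Step 12
Reactants: 17 methyl 2,4-dihydroxybenzoate
Product: 18 methyl 2,4-bis(allyloxy)benzoate
Conditions: allyl bromide, K2CO3, DMF, 60 °C
Reagents that add atoms: allyl bromide, C=CCBr
Why: Double Williamson etherification.

Step 13
Reactants: 16 1-[2-hydroxy-3-iodo-4,6-bis(allyloxy)phenyl]ethan-1-one; 18 methyl 2,4-bis(allyloxy)benzoate
Product: 19 1-[2-hydroxy-3-iodo-4,6-bis(allyloxy)phenyl]-3-ArB-propane-1,3-dione
Conditions: LiN(SiMe3)2 (4 equiv), THF, −78 °C → rt; aq NH4Cl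
Reagents that add atoms: none
Why: Intermolecular crossed Claisen condensation of the phenoxide/enolate dianion with the ester is driven by deprotonation of the 1,3-diketone.

Step 14
Reactants: 19 1-[2-hydroxy-3-iodo-4,6-bis(allyloxy)phenyl]-3-ArB-propane-1,3-dione
Product: 20 1-[2-hydroxy-3-iodo-4,6-bis(allyloxy)phenyl]-2-(3-methylbut-2-en-1-yl)-3-ArB-propane-1,3-dione
Conditions: prenyl bromide (1.1 equiv), K2CO3, acetone, rt
Reagents that add atoms: prenyl bromide, CC(C)=CCBr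
Why: SN2 C-alkylation of the soft 1,3-diketone enolate, the chelated phenol being much less nucleophilic.

Step 15
Reactants: 20 1-[2-hydroxy-3-iodo-4,6-bis(allyloxy)phenyl]-2-(3-methylbut-2-en-1-yl)-3-ArB-propane-1,3-dione
Product: 21 8-iodo-5,7-bis(allyloxy)-2-ArB-3-(3-methylbut-2-en-1-yl)-4H-chromen-4-one
Conditions: p-toluenesulfonic acid monohydrate (10 mol %), toluene, 80 °C
Reagents that add atoms: none
Why: Acid-catalysed cyclodehydration (hemiketal formation, then loss of water) gives the flavone, and because the only free phenol is the one next to iodine, iodine ends up at C8.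

Step 16
Reactants: 21 8-iodo-5,7-bis(allyloxy)-2-ArB-3-(3-methylbut-2-en-1-yl)-4H-chromen-4-one
Product: 23 5,7-bis(allyloxy)-2-ArB-3-(3-methylbut-2-en-1-yl)-4-oxo-4H-chromene-8-carbaldehyde (Fl-CHO), via arylmagnesium chloride 22 (not isolated)
Conditions: iPrMgCl·LiCl, THF, −40 °C; DMF, −40 → 0 °C; aq NH4Cl
Reagents that add atoms: N,N-dimethylformamide, CN(C)C=O
Why: Iodine–magnesium exchange (helped by the two flanking oxygens) followed by Bouveault formylation installs the aldehyde at C8 at a temperature where the hindered chromone carbonyl is not attacked.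

**Union and endgame**

Step 17
Reactants: 13 (4R,5Z)-4-ArB-6-Chr-6-(TBS-oxy)hex-5-en-2-one; 23 Fl-CHO
Product: 26 (1E,5R,6Z)-1-Fl-5-ArB-7-Chr-7-(TBS-oxy)hepta-1,6-dien-3-one, via lithium aldolate 24 (not isolated), via mesylate 25 (not isolated)
Conditions: LiN(iPr)2, THF, −78 °C; 23; MeSO2Cl, −78 → 0 °C; DBU, 0 °C → rt
Reagents that add atoms: none
Why: Directed intermolecular aldol addition of the kinetic methyl-ketone enolate to the non-enolisable aldehyde, then mesylation and E1cB elimination (aldol condensation), joins the two halves as the E-enone without touching the stereocentre.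

Step 18
Reactants: 26 (1E,5R,6Z)-1-Fl-5-ArB-7-Chr-7-(TBS-oxy)hepta-1,6-dien-3-one
Product: 28 (1S,5R,6S)-1-Fl-5-ArB-6-(Chr-carbonyl)-3-(TBS-oxy)cyclohex-2-ene, via C6-epimer mixture 27 (not isolated)
Conditions: tBuMe2SiOTf (1.5 equiv), 2,6-di-tert-butyl-4-methylpyridine, CH2Cl2, −78 → −30 °C; Et3N; then 1,8-diazabicyclo[5.4.0]undec-7-ene (DBU), CH2Cl2, rt
Reagents that add atoms: none
Why: Intramolecular 6-endo Mukaiyama–Michael addition of the silyl enol ether to the silyl-activated enone closes the ring and leaves the silyl group on the new enol oxygen (enol ether fixed at C2=C3); a chair-like closure puts Fl and ArB cis and equatorial (C1 set from C5), and DBU equilibrates the epimerisable C6 to the all-trans isomer.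

Step 19
Reactants: 28 (1S,5R,6S)-1-Fl-5-ArB-6-(Chr-carbonyl)-3-(TBS-oxy)cyclohex-2-ene
Product: 29 (1S,5R,6S)-1-Fl-5-ArB-6-(Chr-carbonyl)cyclohex-2-en-3-yl trifluoromethanesulfonate
Conditions: CsF, PhNTf2, 1,2-dimethoxyethane, rt
Reagents that add atoms: N-phenylbis(trifluoromethanesulfonimide), O=S(=O)(N(c1ccccc1)S(=O)(=O)C(F)(F)F)C(F)(F)F
Why: Fluoride desilylation releases the regiodefined enolate, which is O-triflated as it forms, so the double bond stays at C2=C3.

Step 20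
Reactants: 29 (1S,5R,6S)-1-Fl-5-ArB-6-(Chr-carbonyl)cyclohex-2-en-3-yl trifluoromethanesulfonate
Product: 30 hepta-O-allyl kuwanon W, (1S,5R,6S)-1-Fl-5-ArB-6-(Chr-carbonyl)-3-methylcyclohex-2-ene
Conditions: Me2CuLi (from CuI and MeLi), THF, −20 °C
Reagents that add atoms: lithium dimethylcuprate, [Li+].C[Cu-]C
Why: Cuprate cross-coupling with the enol triflate replaces OTf by methyl with retention of alkene position, and the hindered aryl ketone and the tetrasubstituted chromone are not attacked at this temperature.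

Step 21
Reactants: 30 hepta-O-allyl kuwanon W
Product: 31 kuwanon W
Conditions: Pd(PPh3)4 (10 mol %), morpholine, THF, rt
Reagents that add atoms: none
Why: Allyl transfer to morpholine, catalysed by zerovalent palladium (Tsuji–Trost deallylation), frees all seven phenols under near-neutral conditions that spare the prenyl group, the chromene, the ring alkene and the stereocentres.

**Compound list**
1 | 2,4-dihydroxyacetophenone | CC(=O)c1ccc(O)cc1O | starting material
2 | 3-methylbut-2-enal | CC(C)=CC=O | starting material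
3 | 1-(5-hydroxy-2,2-dimethyl-2H-chromen-6-yl)ethan-1-one | CC(=O)c1ccc2OC(C)(C)C=Cc2c1O | intermediate
4 | 1-[5-(allyloxy)-2,2-dimethyl-2H-chromen-6-yl]ethan-1-one | CC(=O)c1ccc2OC(C)(C)C=Cc2c1OCC=C | intermediate
5 | 2,4-dihydroxybenzaldehyde | O=Cc1ccc(O)cc1O | starting material
6 | 2,4-bis(allyloxy)benzaldehyde | O=Cc1ccc(OCC=C)cc1OCC=C | intermediate
7 | (E)-1-[5-(allyloxy)-2,2-dimethyl-2H-chromen-6-yl]-3-[2,4-bis(allyloxy)phenyl]prop-2-en-1-one | C=CCOc1ccc(/C=C/C(=O)c2ccc3OC(C)(C)C=Cc3c2OCC=C)c(OCC=C)c1 | intermediate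
8 | dimethyl malonate | COC(=O)CC(=O)OC | starting material
9 | dimethyl 2-[(1S)-1-ArB-3-Chr-3-oxopropyl]propanedioate | COC(=O)C(C(=O)OC)[C@@H](c1ccc(OCC=C)cc1OCC=C)CC(=O)c1ccc2OC(C)(C)C=Cc2c1OCC=C | intermediate
10 | methyl (3S)-3-ArB-5-Chr-5-oxopentanoate | COC(=O)C[C@@H](c1ccc(OCC=C)cc1OCC=C)CC(=O)c1ccc2OC(C)(C)C=Cc2c1OCC=C | intermediate
11 | methyl (3R,4Z)-3-ArB-5-Chr-5-(TBS-oxy)pent-4-enoate | COC(=O)C[C@@H](c1ccc(OCC=C)cc1OCC=C)/C=C(\O[Si](C)(C)C(C)(C)C)c1ccc2OC(C)(C)C=Cc2c1OCC=C | intermediate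
12 | (3R,4Z)-3-ArB-5-Chr-5-(TBS-oxy)-N-methoxy-N-methylpent-4-enamide | CON(C)C(=O)C[C@@H](c1ccc(OCC=C)cc1OCC=C)/C=C(\O[Si](C)(C)C(C)(C)C)c1ccc2OC(C)(C)C=Cc2c1OCC=C | intermediate
13 | (4R,5Z)-4-ArB-6-Chr-6-(TBS-oxy)hex-5-en-2-one | CC(=O)C[C@@H](c1ccc(OCC=C)cc1OCC=C)/C=C(\O[Si](C)(C)C(C)(C)C)c1ccc2OC(C)(C)C=Cc2c1OCC=C | intermediate
14 | 2,4,6-trihydroxyacetophenone | CC(=O)c1c(O)cc(O)cc1O | starting material
15 | 1-[2-hydroxy-4,6-bis(allyloxy)phenyl]ethan-1-one | CC(=O)c1c(O)cc(OCC=C)cc1OCC=C | intermediate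
16 | 1-[2-hydroxy-3-iodo-4,6-bis(allyloxy)phenyl]ethan-1-one | CC(=O)c1c(O)c(I)c(OCC=C)cc1OCC=C | intermediate
17 | methyl 2,4-dihydroxybenzoate | COC(=O)c1ccc(O)cc1O | starting material
18 | methyl 2,4-bis(allyloxy)benzoate | COC(=O)c1ccc(OCC=C)cc1OCC=C | intermediate
19 | 1-[2-hydroxy-3-iodo-4,6-bis(allyloxy)phenyl]-3-[2,4-bis(allyloxy)phenyl]propane-1,3-dione | O=C(CC(=O)c1ccc(OCC=C)cc1OCC=C)c1c(O)c(I)c(OCC=C)cc1OCC=C | intermediate
20 | 2-prenyl derivative of 19 | CC(C)=CCC(C(=O)c1ccc(OCC=C)cc1OCC=C)C(=O)c1c(O)c(I)c(OCC=C)cc1OCC=C | intermediate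
21 | 8-iodo-5,7-bis(allyloxy)-2-[2,4-bis(allyloxy)phenyl]-3-(3-methylbut-2-en-1-yl)-4H-chromen-4-one | CC(C)=CCc1c(-c2ccc(OCC=C)cc2OCC=C)oc2c(I)c(OCC=C)cc(OCC=C)c2c1=O | intermediate
22 | flavon-8-ylmagnesium chloride from 21 (not isolated) | CC(C)=CCc1c(-c2ccc(OCC=C)cc2OCC=C)oc2c([Mg]Cl)c(OCC=C)cc(OCC=C)c2c1=O | intermediate
23 | 5,7-bis(allyloxy)-2-[2,4-bis(allyloxy)phenyl]-3-(3-methylbut-2-en-1-yl)-4-oxo-4H-chromene-8-carbaldehyde | CC(C)=CCc1c(-c2ccc(OCC=C)cc2OCC=C)oc2c(C=O)c(OCC=C)cc(OCC=C)c2c1=O | intermediate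
24 | lithium aldolate, (5R,6Z)-1-Fl-1-(lithiooxy)-5-ArB-7-Chr-7-(TBS-oxy)hept-6-en-3-one, both C1 epimers (not isolated) | CC(C)=CCc1c(-c2ccc(OCC=C)cc2OCC=C)oc2c(C(O[Li])CC(=O)C[C@@H](c3ccc(OCC=C)cc3OCC=C)/C=C(\O[Si](C)(C)C(C)(C)C)c3ccc4OC(C)(C)C=Cc4c3OCC=C)c(OCC=C)cc(OCC=C)c2c1=O | intermediate
25 | corresponding C1 methanesulfonate (not isolated) | CC(C)=CCc1c(-c2ccc(OCC=C)cc2OCC=C)oc2c(C(OS(C)(=O)=O)CC(=O)C[C@@H](c3ccc(OCC=C)cc3OCC=C)/C=C(\O[Si](C)(C)C(C)(C)C)c3ccc4OC(C)(C)C=Cc4c3OCC=C)c(OCC=C)cc(OCC=C)c2c1=O | intermediate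
26 | (1E,5R,6Z)-1-Fl-5-ArB-7-Chr-7-(TBS-oxy)hepta-1,6-dien-3-one | CC(C)=CCc1c(-c2ccc(OCC=C)cc2OCC=C)oc2c(/C=C/C(=O)C[C@@H](c3ccc(OCC=C)cc3OCC=C)/C=C(\O[Si](C)(C)C(C)(C)C)c3ccc4OC(C)(C)C=Cc4c3OCC=C)c(OCC=C)cc(OCC=C)c2c1=O | intermediate
27 | (1S,5R)-1-Fl-5-ArB-6-(Chr-carbonyl)-3-(TBS-oxy)cyclohex-2-ene, C6 epimers (not isolated) | CC(C)=CCc1c(-c2ccc(OCC=C)cc2OCC=C)oc2c([C@H]3C=C(O[Si](C)(C)C(C)(C)C)C[C@@H](c4ccc(OCC=C)cc4OCC=C)C3C(=O)c3ccc4OC(C)(C)C=Cc4c3OCC=C)c(OCC=C)cc(OCC=C)c2c1=O | intermediate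
28 | (1S,5R,6S)-1-Fl-5-ArB-6-(Chr-carbonyl)-3-(TBS-oxy)cyclohex-2-ene (all-trans) | CC(C)=CCc1c(-c2ccc(OCC=C)cc2OCC=C)oc2c([C@H]3C=C(O[Si](C)(C)C(C)(C)C)C[C@@H](c4ccc(OCC=C)cc4OCC=C)[C@@H]3C(=O)c3ccc4OC(C)(C)C=Cc4c3OCC=C)c(OCC=C)cc(OCC=C)c2c1=O | intermediate
29 | (1S,5R,6S)-1-Fl-5-ArB-6-(Chr-carbonyl)cyclohex-2-en-3-yl trifluoromethanesulfonate | CC(C)=CCc1c(-c2ccc(OCC=C)cc2OCC=C)oc2c([C@H]3C=C(OS(=O)(=O)C(F)(F)F)C[C@@H](c4ccc(OCC=C)cc4OCC=C)[C@@H]3C(=O)c3ccc4OC(C)(C)C=Cc4c3OCC=C)c(OCC=C)cc(OCC=C)c2c1=O | intermediate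
30 | hepta-O-allyl kuwanon W, (1S,5R,6S)-1-Fl-5-ArB-6-(Chr-carbonyl)-3-methylcyclohex-2-ene | CC(C)=CCc1c(-c2ccc(OCC=C)cc2OCC=C)oc2c([C@H]3C=C(C)C[C@@H](c4ccc(OCC=C)cc4OCC=C)[C@@H]3C(=O)c3ccc4OC(C)(C)C=Cc4c3OCC=C)c(OCC=C)cc(OCC=C)c2c1=O | intermediate
31 | kuwanon W, 8-[(1S,5R,6S)-5-(2,4-dihydroxyphenyl)-6-(5-hydroxy-2,2-dimethyl-2H-chromene-6-carbonyl)-3-methylcyclohex-2-en-1-yl]-2-(2,4-dihydroxyphenyl)-5,7-dihydroxy-3-(3-methylbut-2-en-1-yl)-4H-chromen-4-one | CC(C)=CCc1c(-c2ccc(O)cc2O)oc2c([C@H]3C=C(C)C[C@@H](c4ccc(O)cc4O)[C@@H]3C(=O)c3ccc4c(c3O)C=CC(C)(C)O4)c(O)cc(O)c2c1=O | target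

**Totals**
Total step count: 21. Longest linear sequence: 13 steps (1, 2, 4, 5, 6, 7, 8, 9, 17, 18, 19, 20, 21).

**Steps most likely to fail, with fallbacks**

Step 18 (ring closure). The enone β-carbon carries a hindered, electron-rich flavonyl group, and the chromone carbonyl competes for the silyl Lewis acid. The fallback sets out from 26 and activates the nucleophile instead of the electrophile. Anhydrous Bu4N[Ph3SiF2] in THF at −78 °C cleaves the silyl enol ether to the free aryl-ketone enolate, which closes the ring by an anionic 6-endo Michael addition. This gives the tetrabutylammonium enolate of the cyclised ketone F1 (not isolated). PhNTf2 added to the cold solution triflates this regiodefined enolate, and DBU then equilibrates C6. The sequence comes back to the route at 29 and bypasses 28.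

Step 5 (asymmetric Michael addition). The β-aryl group is a strong donor with an ortho substituent, so hydrogen-bond catalysis may be too slow or poorly selective. The fallback sets out from 7 and uses Lewis-acid catalysis with a preformed silicon nucleophile. Cu(OTf)2 with 2,2′-(propane-2,2-diyl)bis[(4S)-4-tert-butyl-4,5-dihydro-1,3-oxazole] (or its enantiomer, whichever gives the configuration of 10) binds the ketone and the ortho allyloxy oxygen. It catalyses a Mukaiyama–Michael addition of 1-(tert-butylsulfanyl)-1-(trimethylsilyloxy)ethene, with hexafluoropropan-2-ol for turnover, to give S-tert-butyl (3S)-3-ArB-5-Chr-5-oxopentanethioate F2. tBuMe2SiOTf/Et3N converts it into the silyl enol ether S-tert-butyl (3R,4Z)-3-ArB-5-Chr-5-(TBS-oxy)pent-4-enethioate F3. MeNH(OMe)·HCl/iPrMgCl then turns the thioester into the Weinreb amide, so the sequence comes back to the route at 12 and bypasses 9, 10 and 11.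

Step 16 (metalation and formylation of the iodoflavone). Halogen–magnesium exchange on a hindered, electron-rich iodide next to a chromone carbonyl may be slow or unselective. The fallback sets out from 15 and introduces the aldehyde before the flavone is built. Magnesium-mediated ortho-formylation (MgCl2, Et3N, paraformaldehyde, MeCN, reflux) goes only ortho to the free phenol and gives 3-acetyl-2-hydroxy-4,6-bis(allyloxy)benzaldehyde F4. HC(OMe)3 with catalytic pyridinium p-toluenesulfonate in MeOH protects it as 1-[3-(dimethoxymethyl)-2-hydroxy-4,6-bis(allyloxy)phenyl]ethan-1-one F5. Claisen condensation with 18 (LiN(SiMe3)2, THF) gives the acetal diketone F6, and prenyl bromide/K2CO3 gives its 2-prenyl derivative F7. p-Toluenesulfonic acid monohydrate in wet toluene then effects cyclodehydration and acetal hydrolysis together. The sequence comes back to the route at 23 and bypasses 16, 19, 20, 21 and 22.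

**Further compounds**
F1 | step 18 | tetrabutylammonium enolate of (1S,5R)-1-Fl-5-ArB-6-(Chr-carbonyl)cyclohexan-3-one, C2=C3 enolate, C6 epimers | CCCC[N+](CCCC)(CCCC)CCCC.CC(C)=CCc1c(-c2ccc(OCC=C)cc2OCC=C)oc2c([C@H]3C=C([O-])C[C@@H](c4ccc(OCC=C)cc4OCC=C)C3C(=O)c3ccc4OC(C)(C)C=Cc4c3OCC=C)c(OCC=C)cc(OCC=C)c2c1=O
F2 | step 5 | S-tert-butyl (3S)-3-ArB-5-Chr-5-oxopentanethioate | CC(C)(C)SC(=O)C[C@@H](c1ccc(OCC=C)cc1OCC=C)CC(=O)c1ccc2OC(C)(C)C=Cc2c1OCC=C
F3 | step 5 | S-tert-butyl (3R,4Z)-3-ArB-5-Chr-5-(TBS-oxy)pent-4-enethioate | CC(C)(C)SC(=O)C[C@@H](c1ccc(OCC=C)cc1OCC=C)/C=C(\O[Si](C)(C)C(C)(C)C)c1ccc2OC(C)(C)C=Cc2c1OCC=C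
F4 | step 16 | 3-acetyl-2-hydroxy-4,6-bis(allyloxy)benzaldehyde | CC(=O)c1c(O)c(C=O)c(OCC=C)cc1OCC=C
F5 | step 16 | 1-[3-(dimethoxymethyl)-2-hydroxy-4,6-bis(allyloxy)phenyl]ethan-1-one | CC(=O)c1c(O)c(C(OC)OC)c(OCC=C)cc1OCC=C
F6 | step 16 | 1-[3-(dimethoxymethyl)-2-hydroxy-4,6-bis(allyloxy)phenyl]-3-[2,4-bis(allyloxy)phenyl]propane-1,3-dione | COC(OC)c1c(O)c(C(=O)CC(=O)c2ccc(OCC=C)cc2OCC=C)c(OCC=C)cc1OCC=C
F7 | step 16 | 2-(3-methylbut-2-en-1-yl) derivative of F6 | COC(OC)c1c(O)c(C(=O)C(CC=C(C)C)C(=O)c2ccc(OCC=C)cc2OCC=C)c(OCC=C)cc1OCC=C
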